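The earlier runs measured E and Q but not X, so it was impossible for me to read directly the reagent on which E's fall depends, and I had to reach it through E.

| setting | cedar | larch | midnight | summer |
|---|---|---|---|---|
| E | 20 mM | 20 mM | 20 mM | 20 mM |
| X | 1.5 equiv | 2.4 equiv | 1.10 equiv | 1.10 equiv |
| G | 5 equiv | 5 equiv | 5.00 equiv | 5.00 equiv |
| temperature | 86 °C | 100 °C | 80 °C | 105 °C |
| remark | run made earlier | run made earlier |  |  |
| time |  |  | 30 h | 30 h |

| run | time / h | Q / % | E / % |
|---|---|---|---|
| cedar | 4.00 | 9 | 90 |
| cedar | 8.00 | 19 | 80 |
| cedar | 10.0 | 23 | 75 |
| cedar | 15.0 | 27 | 70 |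
| cedar | 20.0 | 34 | 66 |
| larch | 1.33 | 14 | 80 |
| larch | 3.00 | 30 | 70 |
| larch | 4.00 | 33 | 65 |
| larch | 6.00 | 44 | 55 |
| larch | 8.00 | 47 | 48 |

(readings scatter by 1.5 percentage points)

- what may be going on: E + X <-> Q; G + X <-> D

* which of these there is most of at the end, counted by the E in it, midnight (E / Q)
* which of these there is most of at the end, counted by the E in it, summer (E / Q)
* how much there is at the end of the one of these that leads, in percent of the E charged: midnight
* how much there is at the end of the one of these that leads, in percent of the E charged: summer

I took the logarithm of E's remaining fraction to fall in proportion to c(X) times time, with c(X) held at its charge (pseudo-first-order). Cedar reached 80% E at 8.00 h and larch at 1.33 h. With the charges of X counted, larch therefore ran faster by a factor of 3.76, which is one power of ten per 24.3 K.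

Two times then carried the argument. The first is the fall time t_E, the time E needs to reach 80% with X at its charge. Scaled from cedar, it came to 19.2 h for midnight, and scaled from larch, to 1.81 h for summer. The second is the working time t_W, the hours of full-strength X that a flask delivers; G + X stands beside E + X among the steps that may be going on. The number of fall times is t_W/t_E, and E is 80% raised to that power.

Larch's 48% at 8.00 h was worth 4.37 h at its opening pace. Summer is hotter than larch and has less X, so I gave summer that working time, as a judgement. It is shorter than the clock. Midnight is cooler than cedar, and cedar was still falling at its last reading, so I let the clock 30 h stand as an upper limit. Midnight then had 1.56 fall times and E near 70.6%, and summer had 2.42 and E near 58.3%.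

The forecast also put E ahead in both flasks, at 80% for midnight and 59% for summer, noting for summer that “reversal as X runs out favours E further”; its midnight figure stood above mine.

Midnight ended with E leading at 75.4%, and summer with E leading at 57.1%. At the end of midnight, X stood at 59% of its charge. Read back through t_E, midnight's E amounts to 24.4 h of working time, less than the clock.

    E + X ⇌ Q (K = 120 L mol⁻¹, k = 0.630 L mol⁻¹ h⁻¹, Ea = 86.0 kJ mol⁻¹, ΔH = −6.00 kJ mol⁻¹)
    G + X ⇌ D (K = 4.40 L mol⁻¹, k = 0.140 L mol⁻¹ h⁻¹, Ea = 79.0 kJ mol⁻¹, ΔH = 26.0 kJ mol⁻¹)
    (constants at 80 °C)

In a neighbouring flask, midnight with 4.40 equiv of X, t_E shrinks to 4.81 h, so the clock holds 6.24 fall times and E should be near 24.8%. The computed flask has E at 32.0%, and Q leads at 68.0%.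

(The earlier runs and the new flask come from a simulation with constants of no real substance; the scatter is artificial.)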